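## The problem

1. 8-Prenylkaempferol (12) is a flat flavonol. A phloroglucinol-type ring A (C4a, C5–C8, C8a) is fused to a 3-hydroxy-4-pyranone ring C (O1, C2, C3, C4, C4a, C8a), which carries the 4-hydroxyphenyl ring B at C2 (flavonoid numbering is used for all intermediates below).
2. There is no stereocentre and no stereogenic double bond, so the whole selectivity problem is constitutional.
3. Its core is ring A, a pentasubstituted benzene in which C6 and C8 are each flanked by two oxygens and are almost equally nucleophilic. Prenylation of a finished phloroglucinol or flavonol must therefore choose between C6, C8 and the hydroxyl oxygens, and if the prenyl group is put on before ring C is closed, the same ambiguity returns as the choice between the two ortho-hydroxyls of the aryl ketone.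
4. The second problem is the C3 hydroxyl, usually introduced by peroxide or dioxirane oxidation of a molecule that holds, or must later receive, an electron-rich trisubstituted alkene.
5. The third is sensitivity: the prenyl alkene next to the free 7-OH closes to a chroman under acid, hydrogenolysis is excluded, and the free polyphenol is air-sensitive in base.
6. The feature that opens another way is that ring C by itself is the ring of allomaltol (1). O1, C2–H, C3–OH, C4=O, C4a–H and C8a are all present, and the methyl group of 1 sits on C8a and is C8.
7. Ring A then lacks only C7–C6–C5, a three-carbon chain oxygenated at both ends like a malonyl unit, and deprotonation at C8 sends charge through C8a to C4a, the very carbon that must bond to C5.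
8. Ring A can therefore be grown last, with the prenyl group placed on an sp3 carbon and with the O1–C8a–C8 connectivity, which defines "8-prenyl", bought rather than selected.

## Retrosynthesis

**12 ⇒ 11.** The two acetal O–CH2 bonds at O3 and O4' are cut.
- Only the two hydroxyls that exist before ring A is built need masking. The 5-OH and 7-OH are born free in the key step and are never protected, so 11 differs from 12 by two groups only.
- The forward reaction must cleave two MOM ethers with acid mild enough to leave the prenyl alkene beside the 7-OH alone.

**11 ⇒ 9.** The C4a–C5 bond is cut and ring A is opened.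
- Cutting ring C instead (O1–C2, C2–C3) leads back to an acylphloroglucinol with two competing ortho-hydroxyls.
- Cutting C8–C1'' leads back to arene prenylation.
- Cutting C5–C6 would demand an extra ester on C4a.
- The C4a–C5 cut leaves O1–C8a–C8 untouched and turns a pentasubstituted benzene into a linear chain on a monocyclic pyranone, in which each ring-A substituent is simply a chain position.
- The forward reaction is a Claisen-type C-acylation of C4a by the ester carbon C5 with aromatisation. This is the ring-A closure that chalcone synthase performs on its tetraketide. It requires C4a to act as the α-carbon of a dienolate and the pyranone not to be opened.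

**9 ⇒ 8.** The C5–C6 bond is cut, removing one carbonate-level carbon.
- The neighbouring C7–C8 cut would call for a malonyl donor whose acidic CH2 would only protonate the carbanion at C8.
- Cutting C5–C6 lets the least stabilised carbanion of a dianion do the work.
- Precursor 8 is a plain methyl ketone. The forward step must acylate the terminal carbon and not C8 or oxygen.

**8 ⇒ 6 + 7.** The C8–C1'' bond is cut.
- In 6, C8 is the only doubly activated methylene (ketone on one side, vinylogous pyranone carbonyl on the other), while the future C6 is an ordinary ketone methyl. The C6/C8 problem of the arene thus becomes an acidity difference of many orders of magnitude.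
- The cut must precede the addition of C5, because in 9 the C6 methylene would compete.
- The forward reaction is a C-alkylation of a stabilised enolate with prenyl bromide (7).

**6 ⇒ 5.** The C7–C8 bond is cut, removing an acetyl group. The methyl group of 5 is the only acidic C–H, so a lateral (vinylogous) deprotonation and one clean mono-acylation are all that is asked.

**5 ⇒ 3 + 4, 3 ⇒ 2 ⇒ 1.** The C2–C1' biaryl-type bond is cut.
- C2–H of 1 is the β-carbon of the C3 enol and is the natural site of halogenation. After O-protection, the resulting β-bromo enone 3 is an ideal partner for boronic acid 4.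
- The C3 oxygen comes with 1, so no oxidation step appears anywhere in the route.

## Roads not taken

**Alternative 1:** the most obvious route.
- The cut: O1–C2 and C3–OH in ring C, then the C2–C3 aldol bond. Acetophenone A1 and aldehyde A2 give chalcone A3.
- The forward key step: Algar–Flynn–Oyamada oxidative cyclisation of A3 with alkaline hydrogen peroxide.
- Why the chosen plan is better:
  - The 6/8 question is only moved. A1 must carry its single free hydroxyl next to the prenyl group, which costs a selective double protection plus an O-prenylation/rearrangement or an unselective C-prenylation.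
  - A3 bears an alkoxy group at C6' (future C5). This twists the aroyl group and steers the phenoxide towards five-ring (aurone-type) closure, the known weakness of this reaction.
  - The oxidant acts with the prenyl alkene present, and three acetals remain to be cleaved.
  - The chosen plan buys both the C3 oxygen and the O1–C8a–C8 array.

**Alternative 2:**
- The cut: C8–C1'' on the finished flavonol by sigmatropy. Kaempferol A4 is protected at O3, O7 and O4' and prenylated at the chelated O5 to give ether A5.
- The forward key step: a Claisen shift of A5 to C6 followed by a Cope shift to C8.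
- Why the chosen plan is better:
  - The whole skeleton must be in hand first.
  - Three protections depend on the 5-OH reacting last.
  - The regiochemistry is kinetic. The intermediate C6 dienone carries a hydrogen and can re-aromatise before the Cope shift, which diverts material to the C6 series.
  - In the chosen plan the position of the prenyl group is fixed by connectivity and no high-temperature step is needed.

**Alternative 3:**
- The cut: C8–C1'' as a cross-coupling. Fully protected A4 is iodinated to the 8-iodide A6.
- The forward key step: palladium coupling of A6 with prenylboronate A7.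
- Why the chosen plan is better:
  - Halogenation again has to tell C8 from C6, and the outcome depends on the protecting pattern.
  - The allyl-metal partner passes through an η3-prenyl palladium species that can couple at either terminus.
  - Four protecting groups are put on and taken off.
  - The chosen plan makes the same bond by SN2 at a primary allylic carbon with a single possible nucleophilic site.

Key step: step 7

Assumption: 12 has no stereocentre and no stereogenic double bond, so "single enantiomer" is read as the single constitutional isomer drawn (8-prenyl, not 6-prenyl). Compounds 8–10 are racemic at C8, a centre that is erased in step 7.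

## Steps

Step 1
Reactants: 1 allomaltol (5-hydroxy-2-methyl-4H-pyran-4-one)
Product: 2 2-bromo-3-hydroxy-6-methyl-4H-pyran-4-one
Conditions: NBS (1.05 equiv), MeCN, 0 °C to rt, dark
Reagents that add atoms: N-bromosuccinimide, O=C1CCC(=O)N1Br
Why: Electrophilic bromination of an enol: the free OH makes the adjacent C–H carbon (future C2) the enol β-carbon, the site at which 3-hydroxy-4-pyranones take halogen, Mannich and aldol electrophiles, whereas C4a–H is only the α-carbon of a vinylogous ester. Polar conditions in the dark keep the methyl group out of radical bromination.

Step 2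
Reactants: 2 2-bromo-3-hydroxy-6-methyl-4H-pyran-4-one
Product: 3 2-bromo-3-(methoxymethoxy)-6-methyl-4H-pyran-4-one
Conditions: MOMCl (1.3 equiv), i-Pr2NEt (1.5 equiv), CH2Cl2, 0 °C to rt
Reagents that add atoms: chloromethyl methyl ether, COCCl
Why: Williamson-type O-alkylation of an acidic enol. The MOM ether removes the acidic proton before the carbanion steps and withstands Pd/carbonate, amide bases and NaH.

Step 3
Reactants: 3 2-bromo-3-(methoxymethoxy)-6-methyl-4H-pyran-4-one; 4 4-(methoxymethoxy)phenylboronic acid
Product: 5 3-(methoxymethoxy)-2-[4-(methoxymethoxy)phenyl]-6-methyl-4H-pyran-4-one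
Conditions: Pd(dppf)Cl2 (3 mol %), K2CO3 (2 equiv), 1,4-dioxane/H2O, 80 °C
Reagents that add atoms: none
Why: Suzuki–Miyaura coupling; the C2–Br bond belongs to a β-bromo enone (vinylogous acyl bromide) and should add readily to Pd(0). The step sets C2–C1' with ring B already carrying its protected oxygen.

Step 4
Reactants: 5 3-(methoxymethoxy)-2-[4-(methoxymethoxy)phenyl]-6-methyl-4H-pyran-4-one
Product: 6 3-(methoxymethoxy)-2-[4-(methoxymethoxy)phenyl]-6-(2-oxopropyl)-4H-pyran-4-one
Conditions: LDA (1.15 equiv), THF, −78 °C; MeC(O)N(OMe)Me (1.3 equiv), −78 to −40 °C; AcOH quench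
Reagents that add atoms: N-methoxy-N-methylacetamide, CC(=O)N(C)OC
Why: Lateral (vinylogous) deprotonation of a 2-methyl-4-pyranone followed by C-acylation; the methyl group is the only acidic C–H, and attack through the exocyclic carbon restores the pyranone. The Weinreb amide holds the tetrahedral adduct until the quench, so the more acidic product cannot consume the anion and a second acylation is excluded.

Step 5
Reactants: 6 3-(methoxymethoxy)-2-[4-(methoxymethoxy)phenyl]-6-(2-oxopropyl)-4H-pyran-4-one; 7 prenyl bromide (1-bromo-3-methylbut-2-ene)
Product: 8 (±)-3-(methoxymethoxy)-2-[4-(methoxymethoxy)phenyl]-6-(6-methyl-2-oxohept-5-en-3-yl)-4H-pyran-4-one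
Conditions: NaH (1.05 equiv), THF/DMF, 0 °C; 7 (1.1 equiv), 0 °C to rt
Reagents that add atoms: none
Why: Alkylation of an active methylene: C8 lies between the ketone and the vinylogous pyranone carbonyl and is far more acidic than the terminal methyl (future C6), so one equivalent of base addresses C8 alone and the soft primary allylic bromide favours SN2 C-alkylation. The new centre at C8 is racemic and labile and is erased in step 7.

Step 6
Reactants: 8 (±)-3-(methoxymethoxy)-2-[4-(methoxymethoxy)phenyl]-6-(6-methyl-2-oxohept-5-en-3-yl)-4H-pyran-4-one
Product: 9 (±)-methyl 4-{5-(methoxymethoxy)-6-[4-(methoxymethoxy)phenyl]-4-oxo-4H-pyran-2-yl}-7-methyl-3-oxooct-6-enoate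
Conditions: LDA (3.2 equiv), THF, −78 to −20 °C; (MeO)2CO (1.5 equiv), −20 °C to rt; AcOH quench
Reagents that add atoms: dimethyl carbonate, COC(=O)OC
Why: Terminal acylation of a 1,3-dicarbonyl-type dianion: the first equivalent of LDA removes C8–H, the second a methyl proton, and the less stabilised terminal carbanion (C6) is the one that attacks the carbonate. The third equivalent takes up the acidic C6–H of the product so that it does not quench unreacted dianion.

Step 7
Reactants: 9 (±)-methyl 4-{5-(methoxymethoxy)-6-[4-(methoxymethoxy)phenyl]-4-oxo-4H-pyran-2-yl}-7-methyl-3-oxooct-6-enoate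
Product: 11 5,7-dihydroxy-3-(methoxymethoxy)-2-[4-(methoxymethoxy)phenyl]-8-(3-methylbut-2-enyl)-4H-chromen-4-one, via trione tautomer 10 (not isolated)
Conditions: DBU (3 equiv), MeCN, 4 Å MS, 60 °C, argon; pH 5 phosphate buffer work-up
Reagents that add atoms: none
Why: Proposed new method: DBU removes the doubly activated C8–H of 9, the charge spreads through C8=C8a onto C4a and the C4 oxygen (γ-deprotonated vinylogous ester), C4a adds to the ester carbon C5, and loss of methoxide gives trione 10, whose enolisation to the phloroglucinol ring of 11 is irreversible and drains all prior equilibria. The closest known reaction types are the Claisen-type cyclisation of 3,5,7-triketo esters to acylphloroglucinols, which is the laboratory model of chalcone synthase, and the base-induced aromatisation of diketo-dioxinones to resorcylates, where the α-carbon of a six-membered cyclic vinylogous ester is the nucleophile after γ-deprotonation; not yet shown is a 4-pyranone in this role with an ester as acceptor. Ring A closes in the 6-(enolexo)-exo-trig mode. No stereocentre is created and the labile one at C8 disappears. The step needs one productive closure out of several nucleophile/acceptor pairs, and ring size secures it: C8 onto C5 would give a four-membered ring, the C4 oxygen onto C5 an eight-membered one, and C6 onto C4 a bridged aldolate that cannot lose water and reverts. It also needs the 8-prenyl connectivity to survive, which holds as long as the O1–C8a bond is never opened, hence a non-nucleophilic amidine and sieves to take up methanol. A base of moderate strength is chosen on purpose, because a dianion would enolise the C6–C5 ester unit and switch off the acceptor, whereas under reversible proton transfer the minor C8 anion can react through the un-enolised ester.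

Step 8
Reactants: 11 5,7-dihydroxy-3-(methoxymethoxy)-2-[4-(methoxymethoxy)phenyl]-8-(3-methylbut-2-enyl)-4H-chromen-4-one
Product: 12 8-prenylkaempferol (3,5,7-trihydroxy-2-(4-hydroxyphenyl)-8-(3-methylbut-2-enyl)-4H-chromen-4-one)
Conditions: HCl (cat., ca. 0.3 M in MeOH), 0 °C to rt, argon; dilution with water and extraction as soon as the 4'-acetal is gone
Reagents that add atoms: none
Why: Acid-catalysed acetal exchange (methanolysis of MOM ethers), the usual last step for prenylated polyphenols. The enolic 3-O-acetal and the aryl acetal should ionise much faster than the trisubstituted alkene is protonated at this acidity, and only two acetals have to go.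

## Compound list

1 | allomaltol (5-hydroxy-2-methyl-4H-pyran-4-one) | Cc1cc(=O)c(O)co1 | starting material
2 | 2-bromo-3-hydroxy-6-methyl-4H-pyran-4-one | Cc1cc(=O)c(O)c(Br)o1 | intermediate
3 | 2-bromo-3-(methoxymethoxy)-6-methyl-4H-pyran-4-one | Cc1cc(=O)c(OCOC)c(Br)o1 | intermediate
4 | 4-(methoxymethoxy)phenylboronic acid | COCOc1ccc(B(O)O)cc1 | starting material
5 | 3-(methoxymethoxy)-2-[4-(methoxymethoxy)phenyl]-6-methyl-4H-pyran-4-one | Cc1cc(=O)c(OCOC)c(-c2ccc(OCOC)cc2)o1 | intermediate
6 | 3-(methoxymethoxy)-2-[4-(methoxymethoxy)phenyl]-6-(2-oxopropyl)-4H-pyran-4-one | CC(=O)Cc1cc(=O)c(OCOC)c(-c2ccc(OCOC)cc2)o1 | intermediate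
7 | prenyl bromide (1-bromo-3-methylbut-2-ene) | CC(C)=CCBr | starting material
8 | 3-(methoxymethoxy)-2-[4-(methoxymethoxy)phenyl]-6-(6-methyl-2-oxohept-5-en-3-yl)-4H-pyran-4-one (racemic) | CC(=O)C(CC=C(C)C)c1cc(=O)c(OCOC)c(-c2ccc(OCOC)cc2)o1 | intermediate
9 | methyl 4-{5-(methoxymethoxy)-6-[4-(methoxymethoxy)phenyl]-4-oxo-4H-pyran-2-yl}-7-methyl-3-oxooct-6-enoate (racemic) | COC(=O)CC(=O)C(CC=C(C)C)c1cc(=O)c(OCOC)c(-c2ccc(OCOC)cc2)o1 | intermediate
10 | 3-(methoxymethoxy)-2-[4-(methoxymethoxy)phenyl]-8-(3-methylbut-2-enyl)-6H-chromene-4,5,7(8H)-trione (racemic, not isolated) | CC(C)=CCC1C(=O)CC(=O)c2c1oc(-c1ccc(OCOC)cc1)c(OCOC)c2=O | intermediate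
11 | 5,7-dihydroxy-3-(methoxymethoxy)-2-[4-(methoxymethoxy)phenyl]-8-(3-methylbut-2-enyl)-4H-chromen-4-one | CC(C)=CCc1c(O)cc(O)c2c(=O)c(OCOC)c(-c3ccc(OCOC)cc3)oc12 | intermediate
12 | 8-prenylkaempferol | CC(C)=CCc1c(O)cc(O)c2c(=O)c(O)c(-c3ccc(O)cc3)oc12 | target

Total step count: 8. Longest linear sequence: 8 steps (1 to 12).

## Least certain steps

**Step 7 (key step, proposed new method).**
- What may go wrong: the closure may be too slow. The resting anion sits at C6 (β-keto ester enolate, acceptor switched off), and C4a of a pyranone dienolate is a weak nucleophile. A slow closure leaves time for opening of ring C by liberated methoxide and for retro-Claisen loss of the ester.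
- Fallback: known chemistry with the polarity of the closure reversed. The ester sits on C4a and the ketone enolate carbon C6 attacks it, so C5–C6 is made last, as in the toluate route to 1,3-dihydroxyarenes. It sets out from 5 and comes back at 11. Iodination of the only free ring-C position of 5 with NIS should give the C4a iodide F1. Palladium-catalysed methoxycarbonylation (CO, MeOH, Et3N) should give the C4a methyl ester F2. Lateral deprotonation (LDA) and alkylation with 7 should give the homoprenyl ester F3. A second lateral deprotonation and acetylation with N-methoxy-N-methylacetamide should give the keto ester F4. NaH or KOt-Bu should then close F4 by Dieckmann-type attack of the methyl ketone enolate on the ester, with aromatisation to 11.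

**Step 6.**
- What may go wrong: incomplete conversion through proton transfer from the newly formed β-keto ester to unreacted dianion, consumption of the carbonate by the excess amide base, and acylation on an enolate oxygen.
- Fallback: the C6–C7 bond is made instead of C5–C6. It sets out from 5 and comes back at 9, bypassing 6 and 8. Lateral alkylation of 5 with 7 (LDA, THF, −78 °C) should give the homoprenyl pyranone F5. A second lateral deprotonation and trapping with CO2 should give the pyranylacetic acid F6, which is kept cold because it is a vinylogous β-keto acid. Activation with CDI and decarboxylative Claisen condensation with magnesium methyl malonate should give 9.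

**Step 8.**
- What may go wrong: protonation of the prenyl alkene and capture of the tertiary cation by the neighbouring 7-OH (chroman closure) or by methanol, in competition with the slower cleavage of the 4'-O-acetal.
- Fallback: an allyl group, which cannot give a tertiary cation, is carried through the acid step, and the trisubstituted alkene is made last. It sets out from 6 and comes back at 12. Alkylation of 6 with allyl bromide as in step 5 should give the allyl ketone F7. Methoxycarbonylation as in step 6 should give the allyl keto ester F8. Cyclisation as in step 7 should give the protected 8-allylflavonol F9. Acid methanolysis should give 8-allylkaempferol F10. Cross metathesis with 2-methyl-2-butene (second-generation ruthenium catalyst) should give 12.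

**Step 4.**
- What may go wrong: self-condensation of the lateral anion with neutral 5 (conjugate attack at C8a or C2) and proton exchange while acyl transfer is slow.
- Fallback: aldol addition and oxidation in place of acylation. It sets out from 5 and comes back at 6. The lateral anion is added to acetaldehyde, a much faster electrophile at −78 °C, to give the secondary alcohol F11, which is oxidised with Dess–Martin periodinane to 6.

## Further compounds

F1 | step 7 | 5-iodo-3-(methoxymethoxy)-2-[4-(methoxymethoxy)phenyl]-6-methyl-4H-pyran-4-one | Cc1oc(-c2ccc(OCOC)cc2)c(OCOC)c(=O)c1I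
F2 | step 7 | methyl 5-(methoxymethoxy)-6-[4-(methoxymethoxy)phenyl]-2-methyl-4-oxo-4H-pyran-3-carboxylate | COC(=O)c1c(C)oc(-c2ccc(OCOC)cc2)c(OCOC)c1=O
F3 | step 7 | methyl 5-(methoxymethoxy)-6-[4-(methoxymethoxy)phenyl]-2-(4-methylpent-3-enyl)-4-oxo-4H-pyran-3-carboxylate | COC(=O)c1c(CCC=C(C)C)oc(-c2ccc(OCOC)cc2)c(OCOC)c1=O
F4 | step 7 | methyl 5-(methoxymethoxy)-6-[4-(methoxymethoxy)phenyl]-2-(6-methyl-2-oxohept-5-en-3-yl)-4-oxo-4H-pyran-3-carboxylate (racemic) | COC(=O)c1c(C(CC=C(C)C)C(C)=O)oc(-c2ccc(OCOC)cc2)c(OCOC)c1=O
F5 | step 6 | 3-(methoxymethoxy)-2-[4-(methoxymethoxy)phenyl]-6-(4-methylpent-3-enyl)-4H-pyran-4-one | CC(C)=CCCc1cc(=O)c(OCOC)c(-c2ccc(OCOC)cc2)o1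
F6 | step 6 | 2-{5-(methoxymethoxy)-6-[4-(methoxymethoxy)phenyl]-4-oxo-4H-pyran-2-yl}-5-methylhex-4-enoic acid (racemic) | CC(C)=CCC(C(=O)O)c1cc(=O)c(OCOC)c(-c2ccc(OCOC)cc2)o1
F7 | step 8 | 3-(methoxymethoxy)-2-[4-(methoxymethoxy)phenyl]-6-(2-oxohex-5-en-3-yl)-4H-pyran-4-one (racemic) | CC(=O)C(CC=C)c1cc(=O)c(OCOC)c(-c2ccc(OCOC)cc2)o1
F8 | step 8 | methyl 4-{5-(methoxymethoxy)-6-[4-(methoxymethoxy)phenyl]-4-oxo-4H-pyran-2-yl}-3-oxohept-6-enoate (racemic) | COC(=O)CC(=O)C(CC=C)c1cc(=O)c(OCOC)c(-c2ccc(OCOC)cc2)o1
F9 | step 8 | 8-allyl-5,7-dihydroxy-3-(methoxymethoxy)-2-[4-(methoxymethoxy)phenyl]-4H-chromen-4-one | C=CCc1c(O)cc(O)c2c(=O)c(OCOC)c(-c3ccc(OCOC)cc3)oc12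
F10 | step 8 | 8-allylkaempferol | C=CCc1c(O)cc(O)c2c(=O)c(O)c(-c3ccc(O)cc3)oc12
F11 | step 4 | 6-(2-hydroxypropyl)-3-(methoxymethoxy)-2-[4-(methoxymethoxy)phenyl]-4H-pyran-4-one (racemic) | CC(O)Cc1cc(=O)c(OCOC)c(-c2ccc(OCOC)cc2)o1
A1 | alternative 1 | 1-[2-hydroxy-4,6-bis(methoxymethoxy)-3-(3-methylbut-2-enyl)phenyl]ethanone | CC(=O)c1c(O)c(CC=C(C)C)c(OCOC)cc1OCOC
A2 | alternative 1 | 4-(methoxymethoxy)benzaldehyde | COCOc1ccc(C=O)cc1
A3 | alternative 1 | (E)-1-[2-hydroxy-4,6-bis(methoxymethoxy)-3-(3-methylbut-2-enyl)phenyl]-3-[4-(methoxymethoxy)phenyl]prop-2-en-1-one | COCOc1ccc(/C=C/C(=O)c2c(O)c(CC=C(C)C)c(OCOC)cc2OCOC)cc1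
A4 | alternative 2 | kaempferol | O=c1c(O)c(-c2ccc(O)cc2)oc2cc(O)cc(O)c12
A5 | alternative 2 | 3,7-bis(methoxymethoxy)-2-[4-(methoxymethoxy)phenyl]-5-(3-methylbut-2-enyloxy)-4H-chromen-4-one | CC(C)=CCOc1cc(OCOC)cc2oc(-c3ccc(OCOC)cc3)c(OCOC)c(=O)c12
A6 | alternative 3 | 8-iodo-3,5,7-tris(methoxymethoxy)-2-[4-(methoxymethoxy)phenyl]-4H-chromen-4-one | COCOc1ccc(-c2oc3c(I)c(OCOC)cc(OCOC)c3c(=O)c2OCOC)cc1
A7 | alternative 3 | prenylboronic acid pinacol ester | CC(C)=CCB1OC(C)(C)C(C)(C)O1
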